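**Plan**

- Retrosynthesis: the C4 carbinol is cut back to a ketone, and the C2–H/C3–H pair plus the three O-benzyl groups to a 2,3-dihydro-4H-pyran-4-one. The exocyclic C6–CH2 bond is then cut by conjugate addition of an arylethyl Grignard reagent to an achiral 2-aryl-4H-pyran-4-one. The pyranone is cut at C2–C3 (aldol) and O1–C6 (cyclization).
- Enabling feature: the oxane ring O1/C2–C6 carries its oxygen on C4 and ether carbons at C2 and C6, so it is the fully reduced form of a flat γ-pyrone. The aryl group on C2 leaves C6–H as the only open vinylogous-ester β-carbon.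
- Forward: 5-hydroxyvanillin is converted into the 2-aryl-γ-pyrone in 3 steps, and the side-chain bromide is made in 1 step. A Cu-catalysed enantioselective dearomatizing addition joins the halves, followed by hydrogenation and ketone reduction.
- Stereochemistry: C6 (S) comes from the chiral ligand on copper. C2 (S) is relayed from C6 by cis-hydrogenation. C4 (R) comes from axial hydride attack on the chair ketone, giving the all-cis, all-equatorial oxanol.

Key step: step 5

Remark: the target is read as the (2S,4R,6S) isomer, in which aryl, hydroxyl and arylethyl groups are all cis. Ring atoms are numbered as in the target throughout (O1, C2 aryl-bearing, C4 oxygenated, C6 chain-bearing), also where a systematic name numbers differently.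

**Route**

Step 1
Reactants: 1 3,4-dihydroxy-5-methoxybenzaldehyde (5-hydroxyvanillin)
Product: 2 3,4-bis(benzyloxy)-5-methoxybenzaldehyde
Conditions: BnBr (2.4 equiv), K2CO3 (3 equiv), DMF, 60 °C
Reagents that add atoms: benzyl bromide BrCc1ccccc1
Why: Williamson etherification of both phenols; the benzyl ethers should survive the enolate, Dess–Martin, TFA and organocopper steps and are removed in step 6.

Step 2
Reactants: 2 3,4-bis(benzyloxy)-5-methoxybenzaldehyde; 3 (E)-4-methoxybut-3-en-2-one
Product: 4 (E)-5-[3,4-bis(benzyloxy)-5-methoxyphenyl]-5-hydroxy-1-methoxypent-1-en-3-one (racemic)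
Conditions: 3 (1.2 equiv), LiHMDS (1.2 equiv), THF, −78 °C; then 2, −78 °C; AcOH quench at −78 °C
Reagents that add atoms: none
Why: aldol addition of the kinetic lithium enolate of the methyl ketone to the aldehyde; the carbinol centre needs no control because it is oxidized in step 3.

Step 3
Reactants: 4 (E)-5-[3,4-bis(benzyloxy)-5-methoxyphenyl]-5-hydroxy-1-methoxypent-1-en-3-one
Product: 6 2-[3,4-bis(benzyloxy)-5-methoxyphenyl]-4H-pyran-4-one, via diketone 5 (not isolated)
Conditions: Dess–Martin periodinane (1.2 equiv), CH2Cl2, 0 °C to rt; filtration; then TFA (0.3 equiv), toluene, rt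
Reagents that add atoms: none
Why: Dess–Martin oxidation of the β-hydroxy ketone gives the enolized 1,3-diketone, whose enol oxygen adds to the β-methoxy enone and expels methanol (acid-catalysed addition–elimination) to close the aromatic γ-pyrone.

Step 4
Reactants: 7 2-[4-(benzyloxy)phenyl]ethanol
Product: 8 1-(benzyloxy)-4-(2-bromoethyl)benzene
Conditions: CBr4 (1.2 equiv), PPh3 (1.25 equiv), CH2Cl2, 0 °C to rt
Reagents that add atoms: carbon tetrabromide BrC(Br)(Br)Br
Why: Appel reaction, SN2 displacement of the alkoxyphosphonium group by bromide at the primary carbon.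

Step 5
Reactants: 6 2-[3,4-bis(benzyloxy)-5-methoxyphenyl]-4H-pyran-4-one; 8 1-(benzyloxy)-4-(2-bromoethyl)benzene
Product: 11 (S)-2-{2-[4-(benzyloxy)phenyl]ethyl}-6-[3,4-bis(benzyloxy)-5-methoxyphenyl]-2,3-dihydro-4H-pyran-4-one, via Grignard reagent 9 (not isolated), via silyl dienol ether 10 (not isolated)
Conditions: 8, Mg turnings, Et2O, rt, titration; then 6, CuBr·SMe2 (5 mol%), Ph-BPE (single enantiomer, 6 mol%), Me3SiBr (2 equiv), CH2Cl2, −78 °C, slow addition of 9 (1.5 equiv); AcOH/MeOH at −78 °C, then 1 M HCl, THF, 0 °C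
Reagents that add atoms: magnesium [Mg]; bromotrimethylsilane C[Si](C)(C)Br (their atoms remain only in intermediates 9 and 10)
Why: Proposed new method: bromotrimethylsilane reversibly O-silylates the pyranone carbonyl to a 4-silyloxypyrylium ion pair; the diphosphine-bound alkylcopper(I) formed from 9 π-binds C5=C6, adds at C6 to a Cu(III) σ-complex and reductively eliminates the C6–CH2 bond, giving silyl dienol ether 10, which aqueous acid converts into enone 11. The closest known reaction type is the Cu/diphosphine-catalysed enantioselective conjugate addition of Grignard reagents to chromones, N-acyl-4-pyridones and 4-quinolones under Lewis acid activation, together with the racemic addition of Grignard reagents to 4-silyloxypyrylium salts; the extension to a monocyclic 2-aryl-4H-pyran-4-one is the new part. No ring is closed; the flat, achiral pyranone ring is dearomatized into the future oxane. The only new stereocentre (C6) is set by the ligand on copper (catalyst control; attack on the Si face of C6, priorities O1 > C5 > H, is needed for S, and the ligand antipode is to be assigned in a pilot run). The step needs C6 over C2 regioselectivity, 1,4- over 1,2-addition and mono-addition: the aryl group blocks and conjugatively deactivates C2, the soft alkylcopper at −78 °C should avoid the carbonyl, and the product stays masked as dienol ether 10 until work-up. The cold acidic quench is meant to keep 10 from racemizing by oxa-6π ring opening.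

Step 6
Reactants: 11 (S)-2-{2-[4-(benzyloxy)phenyl]ethyl}-6-[3,4-bis(benzyloxy)-5-methoxyphenyl]-2,3-dihydro-4H-pyran-4-one
Product: 12 (2S,6S)-2-(3,4-dihydroxy-5-methoxyphenyl)-6-[2-(4-hydroxyphenyl)ethyl]oxan-4-one
Conditions: H2 (1–3 atm), 10% Pd/C, EtOAc/MeOH, rt
Reagents that add atoms: none
Why: heterogeneous hydrogenation should deliver H2 syn to the C2=C3 face that carries the C6–H (anti to the arylethyl chain), as is general for 2,6-disubstituted 2,3-dihydropyran-4-ones, setting C2 (S) cis to C6, while the same catalyst hydrogenolyses the three benzyl ethers.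

Step 7
Reactants: 12 (2S,6S)-2-(3,4-dihydroxy-5-methoxyphenyl)-6-[2-(4-hydroxyphenyl)ethyl]oxan-4-one
Product: 13 (2S,4R,6S)-2-(3,4-dihydroxy-5-methoxyphenyl)-6-[2-(4-hydroxyphenyl)ethyl]oxan-4-ol
Conditions: NaBH4 (3 equiv), MeOH, −40 to 0 °C; aq NH4Cl
Reagents that add atoms: none
Why: ketone reduction in which the small hydride attacks the chair oxan-4-one (both substituents equatorial) along the axial trajectory, so the new C4 hydroxyl should be equatorial (4R) and cis to both substituents.

**Compound list**

1 | 3,4-dihydroxy-5-methoxybenzaldehyde (5-hydroxyvanillin) | COc1cc(C=O)cc(O)c1O | starting material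
2 | 3,4-bis(benzyloxy)-5-methoxybenzaldehyde | COc1cc(C=O)cc(OCc2ccccc2)c1OCc1ccccc1 | intermediate
3 | (E)-4-methoxybut-3-en-2-one | CO/C=C/C(C)=O | starting material
4 | (E)-5-[3,4-bis(benzyloxy)-5-methoxyphenyl]-5-hydroxy-1-methoxypent-1-en-3-one (racemic) | CO/C=C/C(=O)CC(O)c1cc(OC)c(OCc2ccccc2)c(OCc2ccccc2)c1 | intermediate
5 | (E)-1-[3,4-bis(benzyloxy)-5-methoxyphenyl]-5-methoxypent-4-ene-1,3-dione | CO/C=C/C(=O)CC(=O)c1cc(OC)c(OCc2ccccc2)c(OCc2ccccc2)c1 | intermediate
6 | 2-[3,4-bis(benzyloxy)-5-methoxyphenyl]-4H-pyran-4-one | O=c1ccoc(-c2cc(OC)c(OCc3ccccc3)c(OCc3ccccc3)c2)c1 | intermediate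
7 | 2-[4-(benzyloxy)phenyl]ethanol | OCCc1ccc(OCc2ccccc2)cc1 | starting material
8 | 1-(benzyloxy)-4-(2-bromoethyl)benzene | BrCCc1ccc(OCc2ccccc2)cc1 | intermediate
9 | {2-[4-(benzyloxy)phenyl]ethyl}magnesium bromide | Br[Mg]CCc1ccc(OCc2ccccc2)cc1 | intermediate
10 | (S)-2-{2-[4-(benzyloxy)phenyl]ethyl}-6-[3,4-bis(benzyloxy)-5-methoxyphenyl]-4-(trimethylsilyloxy)-2H-pyran | C[Si](C)(C)OC1=C[C@H](CCc2ccc(OCc3ccccc3)cc2)OC(c2cc(OC)c(OCc3ccccc3)c(OCc3ccccc3)c2)=C1 | intermediate
11 | (S)-2-{2-[4-(benzyloxy)phenyl]ethyl}-6-[3,4-bis(benzyloxy)-5-methoxyphenyl]-2,3-dihydro-4H-pyran-4-one | O=C1C[C@H](CCc2ccc(OCc3ccccc3)cc2)OC(c2cc(OC)c(OCc3ccccc3)c(OCc3ccccc3)c2)=C1 | intermediate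
12 | (2S,6S)-2-(3,4-dihydroxy-5-methoxyphenyl)-6-[2-(4-hydroxyphenyl)ethyl]oxan-4-one | COc1cc([C@@H]2CC(=O)C[C@H](CCc3ccc(O)cc3)O2)cc(O)c1O | intermediate
13 | (2S,4R,6S)-2-(3,4-dihydroxy-5-methoxyphenyl)-6-[2-(4-hydroxyphenyl)ethyl]oxan-4-ol | COc1cc([C@@H]2C[C@H](O)C[C@H](CCc3ccc(O)cc3)O2)cc(O)c1O | target

**Totals**

Total steps: 7. Longest linear sequence: 6 steps (steps 1, 2, 3, 5, 6, 7).

**Steps most likely to fail**

1. Step 5 (proposed new method). The aromatic stabilization of the γ-pyrone may make copper-mediated addition too slow. Uncatalysed addition of the Grignard reagent to the silyloxypyrylium ion pair may erode the enantioselectivity. Electrocyclic ring opening of the 2H-pyran intermediate on warming may scramble C6. The fallback uses known chemistry and builds the ring instead of dearomatizing it; it sets out from Grignard reagent 9 and aldehyde 2 and comes back to the route at target 13. Grignard reagent 9 would be formylated with DMF (Bouveault reaction; aq HCl work-up) to 3-[4-(benzyloxy)phenyl]propanal F1. Brown allylation with the antipode of B-allyldiisopinocampheylborane that gives the S alcohol (Et2O, −78 °C; NaOH/H2O2) should give (S)-1-[4-(benzyloxy)phenyl]hex-5-en-3-ol F2. Prins cyclization of F2 with aldehyde 2 (TFA, CH2Cl2, 0 °C), through a chair oxocarbenium ion with all substituents equatorial, should give (2S,4R,6S)-2-[3,4-bis(benzyloxy)-5-methoxyphenyl]-6-{2-[4-(benzyloxy)phenyl]ethyl}oxan-4-yl trifluoroacetate F3. Methanolysis (K2CO3, MeOH) would give (2S,4R,6S)-2-[3,4-bis(benzyloxy)-5-methoxyphenyl]-6-{2-[4-(benzyloxy)phenyl]ethyl}oxan-4-ol F4, and hydrogenolysis of F4 (H2, Pd/C, EtOAc/MeOH) gives 13. The known weakness of this path is partial racemization by oxonia-Cope exchange with an electron-rich aryl aldehyde.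

2. Step 6. Benzyl ether cleavage may outrun reduction of the vinylogous-ester C=C, so that the reduction stalls. Forcing conditions may then cause hydrogenolysis of the benzylic C2–O1 ring bond or lower the facial selectivity. The fallback sets out from 11 and comes back at 12, separating the C=C reduction from the debenzylation. Conjugate reduction of 11 with L-Selectride (THF, −78 °C; axial hydride delivery to C2, enolate protonated on work-up) should give (2S,6S)-2-[3,4-bis(benzyloxy)-5-methoxyphenyl]-6-{2-[4-(benzyloxy)phenyl]ethyl}oxan-4-one F5. A brief hydrogenolysis of F5 (H2, 1 atm, Pd/C, EtOAc) would then give 12.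

3. Step 2. The enolate of the methoxy enone may self-condense, and the electron-rich benzylic aldol may undergo retro-aldol cleavage or dehydration before it is oxidized. The fallback sets out from aldehyde 2 and comes back at diketone 5, replacing the aldol/oxidation pair by a C-acylation. Pinnick oxidation of 2 (NaClO2, NaH2PO4, 2-methyl-2-butene, t-BuOH/H2O) would give 3,4-bis(benzyloxy)-5-methoxybenzoic acid F6. Oxalyl chloride with catalytic DMF (CH2Cl2) would give 3,4-bis(benzyloxy)-5-methoxybenzoyl chloride F7. Acylation of the lithium enolate of 3 (2 equiv of 3 and LiHMDS, THF, −78 °C) with F7 should give 5, which is cyclized with TFA as in step 3.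

**Further compounds**

F1 | step 5 | 3-[4-(benzyloxy)phenyl]propanal | O=CCCc1ccc(OCc2ccccc2)cc1
F2 | step 5 | (S)-1-[4-(benzyloxy)phenyl]hex-5-en-3-ol | C=CC[C@H](CCc1ccc(OCc2ccccc2)cc1)O
F3 | step 5 | (2S,4R,6S)-2-[3,4-bis(benzyloxy)-5-methoxyphenyl]-6-{2-[4-(benzyloxy)phenyl]ethyl}oxan-4-yl trifluoroacetate | COc1cc([C@@H]2C[C@H](OC(=O)C(F)(F)F)C[C@H](CCc3ccc(OCc4ccccc4)cc3)O2)cc(OCc2ccccc2)c1OCc1ccccc1
F4 | step 5 | (2S,4R,6S)-2-[3,4-bis(benzyloxy)-5-methoxyphenyl]-6-{2-[4-(benzyloxy)phenyl]ethyl}oxan-4-ol | COc1cc([C@@H]2C[C@H](O)C[C@H](CCc3ccc(OCc4ccccc4)cc3)O2)cc(OCc2ccccc2)c1OCc1ccccc1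
F5 | step 6 | (2S,6S)-2-[3,4-bis(benzyloxy)-5-methoxyphenyl]-6-{2-[4-(benzyloxy)phenyl]ethyl}oxan-4-one | COc1cc([C@@H]2CC(=O)C[C@H](CCc3ccc(OCc4ccccc4)cc3)O2)cc(OCc2ccccc2)c1OCc1ccccc1
F6 | step 2 | 3,4-bis(benzyloxy)-5-methoxybenzoic acid | COc1cc(C(=O)O)cc(OCc2ccccc2)c1OCc1ccccc1
F7 | step 2 | 3,4-bis(benzyloxy)-5-methoxybenzoyl chloride | COc1cc(C(Cl)=O)cc(OCc2ccccc2)c1OCc1ccccc1
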